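**Strategy.** Elemane numbering is used: the cyclohexane is C5–C10 (C6 lactone oxygen, C7 ring fusion, C8 angelate, C9 acetate, C10 quaternary, C5 isopropenyl). The ring is cut into two three-carbon halves joined in one flask: zinc Barbier allylation of an epoxy aldehyde (C8–C10) with a 3-(bromomethyl)butenolide bearing an allylsilane (C5–C7) makes C7–C8; BF3 then opens the tertiary propargylic oxirane at C10 with the allylsilane, making C5–C10. This exploits the trans C9–O/C10–C5 array, the C5 isopropenyl group and the all-equatorial ring; four stereocentres (C5, C7, C8, C10) are relayed from a Sharpless epoxide and the C6 carbinol. The C10 ethynyl group becomes the (Z)-enol acetate last.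

Key step: step 9

Remark: 1 is assumed to be bought as the pure E isomer and aldehyde 3 to be carried as a dried solution (volatile); in the benzofuranone names C3a, C4, C5, C6, C7, C7a are elemane C7, C8, C9, C10, C5, C6.

Step 1
Reactants: 1 (2E)-3-methylpent-2-en-4-yn-1-ol
Product: 2 [(2S,3S)-3-ethynyl-3-methyloxiran-2-yl]methanol
Conditions: Ti(OiPr)4 (0.2 equiv), L-(+)-diisopropyl tartrate (0.25 equiv), t-BuOOH (anhydrous, decane), 4 Å molecular sieves, CH2Cl2, −20 °C
Reagents that add atoms: tert-butyl hydroperoxide, CC(C)(C)OO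
Why: Sharpless asymmetric epoxidation; the L-(+)-tartrate titanium complex should deliver oxygen to the face that gives the (2S,3S) epoxide of an E-trisubstituted allylic alcohol, setting C9 and C10 together.

Step 2
Reactants: 2 [(2S,3S)-3-ethynyl-3-methyloxiran-2-yl]methanol
Product: 3 (2R,3S)-3-ethynyl-3-methyloxirane-2-carbaldehyde
Conditions: TEMPO (0.1 equiv), PhI(OAc)2, CH2Cl2, 0 °C → rt; short silica pad, kept in solution
Reagents that add atoms: none
Why: Oxoammonium (TEMPO) oxidation of a primary alcohol stops at the aldehyde under non-basic conditions, so the oxirane and the C9 centre next to the new aldehyde should survive.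

Step 3
Reactants: 4 ethyl but-2-ynoate; 5 (trimethylsilyl)methylmagnesium chloride
Product: 6 ethyl (2E)-3-methyl-4-(trimethylsilyl)but-2-enoate
Conditions: 5, CuI (1.1 equiv), THF, −40 °C; then 4, −78 °C; aq. NH4Cl at −78 °C
Reagents that add atoms: (trimethylsilyl)methylcopper, C[Si](C)(C)C[Cu] (formed in the flask from 5 and CuI)
Why: syn-Carbocupration of the ynoate followed by protonation with retention should place CH2SiMe3 trans to the ester, which fixes the E allylsilane geometry.

Step 4
Reactants: 6 ethyl (2E)-3-methyl-4-(trimethylsilyl)but-2-enoate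
Product: 7 (2E)-3-methyl-4-(trimethylsilyl)but-2-en-1-ol
Conditions: i-Bu2AlH (2.2 equiv), CH2Cl2, −78 → 0 °C; aq. Rochelle salt
Reagents that add atoms: none
Why: 1,2-Reduction of the enoate by the aluminium hydride gives the allylic alcohol without touching the allylsilane or the olefin geometry.

Step 5
Reactants: 7 (2E)-3-methyl-4-(trimethylsilyl)but-2-en-1-ol
Product: 8 (2E)-3-methyl-4-(trimethylsilyl)but-2-enal
Conditions: activated MnO2, CH2Cl2, rt
Reagents that add atoms: none
Why: Neutral allylic oxidation with MnO2 is selective for the allylic alcohol and should leave the acid- and fluoride-labile allylsilane intact.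

Step 6
Reactants: 8 (2E)-3-methyl-4-(trimethylsilyl)but-2-enal; 9 vinylmagnesium bromide
Product: 10 (3S,4E)-5-methyl-6-(trimethylsilyl)hexa-1,4-dien-3-ol
Conditions: 9 + ZnCl2 (0.5 equiv per 9), then 1,4-dioxane to remove magnesium halide; (−)-MIB [(2S)-3-exo-morpholinoisoborneol, 10 mol%], 8, toluene, −20 → 0 °C; aq. NH4Cl
Reagents that add atoms: divinylzinc, C=C[Zn]C=C (formed in the flask from 9 and ZnCl2)
Why: Amino alcohol-catalysed enantioselective 1,2-addition of a vinylzinc reagent; the (−)-MIB zinc complex should direct the vinyl group to the Si face of the aldehyde, which sets C6 as S.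

Step 7
Reactants: 10 (3S,4E)-5-methyl-6-(trimethylsilyl)hexa-1,4-dien-3-ol; 11 2-(bromomethyl)prop-2-enoic acid
Product: 12 (3S,4E)-5-methyl-6-(trimethylsilyl)hexa-1,4-dien-3-yl 2-(bromomethyl)prop-2-enoate
Conditions: N,N'-diisopropylcarbodiimide, DMAP (5 mol%), CH2Cl2, −10 → 0 °C
Reagents that add atoms: none
Why: Steglich esterification under near-neutral conditions acylates the bis-allylic alcohol with retention at C6; low temperature and little DMAP should spare the allylic bromide.

Step 8
Reactants: 12 (3S,4E)-5-methyl-6-(trimethylsilyl)hexa-1,4-dien-3-yl 2-(bromomethyl)prop-2-enoate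
Product: 13 (5R)-3-(bromomethyl)-5-[(1E)-2-methyl-3-(trimethylsilyl)prop-1-en-1-yl]furan-2(5H)-one
Conditions: second-generation Hoveyda–Grubbs catalyst RuCl2(H2IMes)(=CH-C6H4-2-OiPr) (5–10 mol%), toluene (dilute), 60 °C, argon sparge
Reagents that add atoms: none
Why: Ring-closing metathesis between the vinyl group and the acrylate closes the butenolide with loss of ethene; the trisubstituted allylsilane olefin is too hindered to compete and C6 is untouched.

Step 9
Reactants: 3 (2R,3S)-3-ethynyl-3-methyloxirane-2-carbaldehyde; 13 (5R)-3-(bromomethyl)-5-[(1E)-2-methyl-3-(trimethylsilyl)prop-1-en-1-yl]furan-2(5H)-one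
Product: 16 (3aR,4R,5R,6R,7S,7aR)-6-ethynyl-4,5-dihydroxy-6-methyl-3-methylidene-7-(prop-1-en-2-yl)hexahydro-1-benzofuran-2(3H)-one, via allylzinc bromide 14 (not isolated), via epoxy zinc alkoxide 15 (not isolated)
Conditions: activated Zn dust, 13 + 3 (1.5 equiv), THF, 0 °C (Barbier mode); then CH2Cl2 (to about 4:1 CH2Cl2/THF), −78 °C, BF3·OEt2 (4 equiv), −78 → −40 °C; sat. aq. NaHCO3
Reagents that add atoms: none
Why: Zinc inserts into the allylic bromide of 13 and the allylzinc 14 adds through C7 to the aldehyde of 3 in a closed chair transition state; BF3 then activates the oxirane of the alkoxide 15 and the allylsilane attacks C10 through its γ-carbon C5 with loss of silicon, so C7–C8 and C5–C10 form in one flask. The closest known types are the Barbier allylation of aldehydes with 3-(bromomethyl)butenolides and the Lewis acid epoxide-initiated cyclisation terminated by an allylsilane (Hosomi–Sakurai type). The cyclohexane closes 6-endo at the oxirane (both oxirane carbons end up in the ring) and exo at the allylsilane, through a chair in which every ring substituent is equatorial. C7 is set by attack anti to the C6 side chain, C8 by the chair of the E-configured cyclic allylzinc (anti adduct, which zinc chelation between aldehyde and oxirane oxygens should reinforce), C10 by inversion at the oxirane carbon, and C5 by equatorial placement of the nascent isopropenyl group. The step needs opening at C10 rather than C9, which the substrate secures because C10 is tertiary and propargylic while C9 is secondary and deactivated by the neighbouring C8 oxygen; Barbier mode keeps the unstable allylzinc from accumulating.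

Step 10
Reactants: 16 (3aR,4R,5R,6R,7S,7aR)-6-ethynyl-4,5-dihydroxy-6-methyl-3-methylidene-7-(prop-1-en-2-yl)hexahydro-1-benzofuran-2(3H)-one; 17 (2Z)-2-methylbut-2-enoic acid (angelic acid)
Product: 18 (3aS,4R,5R,6R,7S,7aR)-6-ethynyl-5-hydroxy-6-methyl-3-methylidene-2-oxo-7-(prop-1-en-2-yl)octahydro-1-benzofuran-4-yl (2Z)-2-methylbut-2-enoate
Conditions: 17, 2,4,6-trichlorobenzoyl chloride, Et3N, toluene, rt; then 16, toluene, 70 °C (no DMAP)
Reagents that add atoms: (2Z)-2-methylbut-2-enoic 2,4,6-trichlorobenzoic anhydride, C/C=C(/C)C(=O)OC(=O)c1c(Cl)cc(Cl)cc1Cl (formed in the flask from 17 and 2,4,6-trichlorobenzoyl chloride)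
Why: Yamaguchi esterification through the mixed anhydride should acylate the less hindered equatorial 8-OH (9-OH is neopentylic, next to quaternary C10) and, run without DMAP, should avoid angelate-to-tiglate isomerisation.

Step 11
Reactants: 18 (3aS,4R,5R,6R,7S,7aR)-6-ethynyl-5-hydroxy-6-methyl-3-methylidene-2-oxo-7-(prop-1-en-2-yl)octahydro-1-benzofuran-4-yl (2Z)-2-methylbut-2-enoate
Product: 19 (3aS,4R,5R,6R,7S,7aR)-5-acetoxy-6-ethynyl-6-methyl-3-methylidene-2-oxo-7-(prop-1-en-2-yl)octahydro-1-benzofuran-4-yl (2Z)-2-methylbut-2-enoate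
Conditions: Ac2O, pyridine, DMAP (0.3 equiv), CH2Cl2, rt
Reagents that add atoms: acetic anhydride, CC(=O)OC(C)=O
Why: DMAP-catalysed acetylation of the remaining hindered secondary alcohol; no stereocentre is touched and the free 9-OH is removed before the alkyne is activated.

Step 12
Reactants: 19 (3aS,4R,5R,6R,7S,7aR)-5-acetoxy-6-ethynyl-6-methyl-3-methylidene-2-oxo-7-(prop-1-en-2-yl)octahydro-1-benzofuran-4-yl (2Z)-2-methylbut-2-enoate
Product: 20 (3aS,4R,5R,6S,7S,7aR)-5-acetoxy-6-[(Z)-2-acetoxyethenyl]-6-methyl-3-methylidene-2-oxo-7-(prop-1-en-2-yl)octahydro-1-benzofuran-4-yl (2Z)-2-methylbut-2-enoate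
Conditions: AcOH (2 equiv), Ru(η3-CH2C(CH3)CH2)2(Ph2P(CH2)4PPh2) (5 mol%), toluene, 50 °C
Reagents that add atoms: acetic acid, CC(=O)O
Why: Ruthenium-catalysed anti-Markovnikov addition of a carboxylic acid to a terminal alkyne through a vinylidene complex should give the (Z)-enol ester, with the sensitive enol acetate made last.

**Compound list**

1 | (2E)-3-methylpent-2-en-4-yn-1-ol | OC/C=C(\C)C#C | starting material
2 | [(2S,3S)-3-ethynyl-3-methyloxiran-2-yl]methanol | OC[C@@H]1O[C@@]1(C)C#C | intermediate
3 | (2R,3S)-3-ethynyl-3-methyloxirane-2-carbaldehyde | O=C[C@@H]1O[C@@]1(C)C#C | intermediate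
4 | ethyl but-2-ynoate | CC#CC(=O)OCC | starting material
5 | (trimethylsilyl)methylmagnesium chloride | C[Si](C)(C)C[Mg]Cl | starting material
6 | ethyl (2E)-3-methyl-4-(trimethylsilyl)but-2-enoate | CCOC(=O)/C=C(\C)C[Si](C)(C)C | intermediate
7 | (2E)-3-methyl-4-(trimethylsilyl)but-2-en-1-ol | OC/C=C(\C)C[Si](C)(C)C | intermediate
8 | (2E)-3-methyl-4-(trimethylsilyl)but-2-enal | O=C/C=C(\C)C[Si](C)(C)C | intermediate
9 | vinylmagnesium bromide | C=C[Mg]Br | starting material
10 | (3S,4E)-5-methyl-6-(trimethylsilyl)hexa-1,4-dien-3-ol | C=C[C@H](O)/C=C(\C)C[Si](C)(C)C | intermediate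
11 | 2-(bromomethyl)prop-2-enoic acid | OC(=O)C(=C)CBr | starting material
12 | (3S,4E)-5-methyl-6-(trimethylsilyl)hexa-1,4-dien-3-yl 2-(bromomethyl)prop-2-enoate | C=C[C@H](OC(=O)C(=C)CBr)/C=C(\C)C[Si](C)(C)C | intermediate
13 | (5R)-3-(bromomethyl)-5-[(1E)-2-methyl-3-(trimethylsilyl)prop-1-en-1-yl]furan-2(5H)-one | O=C1O[C@H](/C=C(\C)C[Si](C)(C)C)C=C1CBr | intermediate
14 | {(5R)-5-[(1E)-2-methyl-3-(trimethylsilyl)prop-1-en-1-yl]-2-oxo-2,5-dihydrofuran-3-yl}methylzinc bromide | O=C1O[C@H](/C=C(\C)C[Si](C)(C)C)C=C1C[Zn]Br | intermediate (not isolated)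
15 | bromozinc alkoxide of (4R,5R)-4-{(R)-[(2S,3S)-3-ethynyl-3-methyloxiran-2-yl](hydroxy)methyl}-3-methylidene-5-[(1E)-2-methyl-3-(trimethylsilyl)prop-1-en-1-yl]oxolan-2-one (descriptors of the parent alcohol) | C=C1C(=O)O[C@H](/C=C(\C)C[Si](C)(C)C)[C@H]1[C@@H](O[Zn]Br)[C@@H]2O[C@@]2(C)C#C | intermediate (not isolated)
16 | (3aR,4R,5R,6R,7S,7aR)-6-ethynyl-4,5-dihydroxy-6-methyl-3-methylidene-7-(prop-1-en-2-yl)hexahydro-1-benzofuran-2(3H)-one | C=C1C(=O)O[C@H]2[C@H]1[C@@H](O)[C@H](O)[C@@](C)(C#C)[C@@H]2C(=C)C | intermediate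
17 | (2Z)-2-methylbut-2-enoic acid (angelic acid) | C/C=C(/C)C(=O)O | starting material
18 | (3aS,4R,5R,6R,7S,7aR)-6-ethynyl-5-hydroxy-6-methyl-3-methylidene-2-oxo-7-(prop-1-en-2-yl)octahydro-1-benzofuran-4-yl (2Z)-2-methylbut-2-enoate | C=C1C(=O)O[C@H]2[C@H]1[C@@H](OC(=O)/C(C)=C\C)[C@H](O)[C@@](C)(C#C)[C@@H]2C(=C)C | intermediate
19 | (3aS,4R,5R,6R,7S,7aR)-5-acetoxy-6-ethynyl-6-methyl-3-methylidene-2-oxo-7-(prop-1-en-2-yl)octahydro-1-benzofuran-4-yl (2Z)-2-methylbut-2-enoate | C=C1C(=O)O[C@H]2[C@H]1[C@@H](OC(=O)/C(C)=C\C)[C@H](OC(C)=O)[C@@](C)(C#C)[C@@H]2C(=C)C | intermediate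
20 | (3aS,4R,5R,6S,7S,7aR)-5-acetoxy-6-[(Z)-2-acetoxyethenyl]-6-methyl-3-methylidene-2-oxo-7-(prop-1-en-2-yl)octahydro-1-benzofuran-4-yl (2Z)-2-methylbut-2-enoate | C=C1C(=O)O[C@H]2[C@H]1[C@@H](OC(=O)/C(C)=C\C)[C@H](OC(C)=O)[C@@](C)(/C=C\OC(C)=O)[C@@H]2C(=C)C | target

**Step count.** Total: 12 steps. Longest linear sequence: 10 steps (4 → 20, steps 3–12).

**Steps most likely to fail**

Risk 1, step 9. Several processes could defeat the one-flask sequence:
- mismatched facial selectivity in the allylation, if reagent control from C6 works against the intrinsic bias of the α-oxiranyl aldehyde;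
- hydride shift in the BF3-activated oxirane, giving a C9 ketone;
- a free propargylic cation that erodes inversion at C10;
- capture of the activated oxirane by THF;
- protodesilylation or 1,4-elimination of the allylsilane across the allylic C6–O bond before ring closure.

The fallback sets out from 3 and 13 and returns at 16. It separates the two bond formations and switches the closure to a Nicholas reaction. Indium powder in THF/H2O should join 3 and 13 under chelation control to the isolated epoxy alcohol F1. Co2(CO)8 in CH2Cl2 should convert its terminal alkyne into the hexacarbonyldicobalt complex F2. BF3·OEt2 at −78 °C should then open the oxirane at C10 to the cobalt-stabilised propargylic cation, which the allylsilane traps to give the cyclised complex F3. This closure is stereoconvergent: the chair places the bulky cluster equatorial and the methyl axial, so C10 no longer depends on clean inversion. (NH4)2Ce(NO3)6 in acetone at low temperature should remove cobalt and give 16.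

Risk 2, step 10. The acylation may not discriminate 8-OH from 9-OH, the angeloyl group may isomerise to tigloyl under forcing conditions, or the lactone may migrate from O6 to the free O8.

The fallback sets out from 16 and returns at 19, skipping 18; it reverses the order of acylation with a temporary silyl group. Et3SiCl/imidazole at −40 °C should silylate the less hindered 8-OH to the silyl ether F4, a cold reaction that is easier to stop at one hydroxyl than a hot acylation. Ac2O/DMAP should acetylate 9-OH to give F5. HF·pyridine in THF should remove the silyl group under acidic conditions that should not move the acetate, giving the hydroxy acetate F6. Yamaguchi angeloylation of the single free hydroxyl should then give 19.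

Risk 3, step 12. Vinylidene formation may be slow at the neopentyl alkyne, Z selectivity may erode or Markovnikov addition may compete, and ruthenium may promote migration of the exocyclic lactone olefin.

The fallback sets out from 19 and returns at 20. Anti-Markovnikov hydration with [Ru(C5H5)(CH3CN)3]PF6 and 5,5′-bis(trifluoromethyl)-2,2′-bipyridine in NMP/H2O should give the aldehyde F7. Ac2O, Et3N and DMAP should give the enol acetates, from which the Z isomer 20 would be separated from the E isomer F8. This route gives up stereocontrol in exchange for robust chemistry.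

**Further compounds**

F1 | step 9 | epoxy alcohol, (4R,5R)-4-{(R)-[(2S,3S)-3-ethynyl-3-methyloxiran-2-yl](hydroxy)methyl}-3-methylidene-5-[(1E)-2-methyl-3-(trimethylsilyl)prop-1-en-1-yl]oxolan-2-one | C=C1C(=O)O[C@H](/C=C(\C)C[Si](C)(C)C)[C@H]1[C@@H](O)[C@@H]2O[C@@]2(C)C#C
F2 | step 9 | hexacarbonyldicobalt alkyne complex of F1 | C=C1C(=O)O[C@H](/C=C(\C)C[Si](C)(C)C)[C@H]1[C@@H](O)[C@@H]2O[C@@]2(C)C34[CH]5[Co]3(=C=O)(=C=O)(=C=O)[Co]45(=C=O)(=C=O)=C=O
F3 | step 9 | hexacarbonyldicobalt alkyne complex of 16 | C=C1C(=O)O[C@H]2[C@H]1[C@@H](O)[C@H](O)[C@@](C)(C34[CH]5[Co]3(=C=O)(=C=O)(=C=O)[Co]45(=C=O)(=C=O)=C=O)[C@@H]2C(=C)C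
F4 | step 10 | 8-O-triethylsilyl ether of 16 (silyl ether at benzofuranone C4, free 5-OH) | C=C1C(=O)O[C@H]2[C@H]1[C@@H](O[Si](CC)(CC)CC)[C@H](O)[C@@](C)(C#C)[C@@H]2C(=C)C
F5 | step 10 | 9-O-acetate of F4 (4-triethylsilyloxy, 5-acetoxy) | C=C1C(=O)O[C@H]2[C@H]1[C@@H](O[Si](CC)(CC)CC)[C@H](OC(C)=O)[C@@](C)(C#C)[C@@H]2C(=C)C
F6 | step 10 | 9-O-acetate of 16 with free 8-OH (4-hydroxy, 5-acetoxy) | C=C1C(=O)O[C@H]2[C@H]1[C@@H](O)[C@H](OC(C)=O)[C@@](C)(C#C)[C@@H]2C(=C)C
F7 | step 12 | aldehyde from 19, with 2-oxoethyl in place of ethynyl at C10 | C=C1C(=O)O[C@H]2[C@H]1[C@@H](OC(=O)/C(C)=C\C)[C@H](OC(C)=O)[C@@](C)(CC=O)[C@@H]2C(=C)C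
F8 | step 12 | E enol acetate isomer of 20 | C=C1C(=O)O[C@H]2[C@H]1[C@@H](OC(=O)/C(C)=C\C)[C@H](OC(C)=O)[C@@](C)(/C=C/OC(C)=O)[C@@H]2C(=C)C
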